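1. A leftover first: at the last reading, 2.50 h, the north run still holds 70.9 % of its substrate, and the south-west run 85.0 %. So neither flask has run dry, and the feed's length is what I must judge.

in all of them: precatalyst 3.4 mM
- north: substrate 0.067 M (fed, over 12 min); run made earlier
- south-west: substrate 0.15 M (fed, over 12 min); run made earlier
- spring: substrate 0.10 M (fed, over 12 min); time 4.0 h
- dusk: substrate 0.10 M (fed, over 20 min); time 4.0 h
- dawn: substrate 0.10 M (fed, over 25 min); time 4.0 h
- autumn: substrate 0.10 M (fed, over 40 min); time 4.0 h

| run | time / h | target / % | substrate / % |
|---|---|---|---|
| north | 0.167 | 0.1 | 82.1 |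
| north | 0.500 | 1.1 | 97.9 |
| north | 0.833 | 4.7 | 96.8 |
| north | 1.33 | 9.4 | 90.5 |
| north | 2.00 | 17.5 | 79.8 |
| north | 2.50 | 25.8 | 70.9 |
| south-west | 0.167 | 1.1 | 82.9 |
| south-west | 0.500 | 2.3 | 97.2 |
| south-west | 0.833 | 1.6 | 96.9 |
| south-west | 1.33 | 6.0 | 94.6 |
| south-west | 2.00 | 11.4 | 88.4 |
| south-west | 2.50 | 14.2 | 85.0 |

(readings scatter by 1 percentage point)

- amounts and yields of target count crystals too
- given per volume of solution although it is solid: crystals
- what may be going on: substrate + free catalyst -> catalyst intermediate; catalyst intermediate -> free catalyst + target; precatalyst -> free catalyst; crystals <-> target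
- percentages count the whole charge, also what has not yet gone in
- "hardly changes" means that all values lie within two and a half points (for a concentration: within two and a half percent of the largest)

* amount of target at the end, in percent of the substrate charged for spring, dusk, dawn, autumn, in this order
* how the row runs (falls, then rises / falls all the way / rises, then falls / hardly changes / rises all the way)

2. I read the late rate of target formation between 1.33 h and 2.50 h. North gives 9.39 mM h⁻¹ and south-west 10.5 mM h⁻¹. At 2.00 h, c(substrate) reads 53.5 mM in north and 133 mM in south-west. The apparent order in substrate is therefore a scattered 0.124.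

3. I fold rate, feed time and charge into one number, the feed number N: the share of the charge that the late rate turns over during the feed. It also equals consumption divided by feed rate. With the higher reading, spring has N = 2.10 %. In autumn the feed rate is 150 mM h⁻¹, and the late rate reads 10.5 mM h⁻¹.

4. First round: N puts the share turned over during the spring feed at 2.10 %. Second round: I put that share back in, weighted by the order, and get a change of rate of 0.261 %. I expect a row that hardly changes.

5. Was one number enough? For the shape, yes; for the height, no. N holds no lag, so I commit to the shape and name no height.

6. The forecast is 35 %, 35 %, 35 %, 34.7 %, shape hardly changes: “feed time should barely matter”. It gives a height; I give none.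

7. The flask gives 43.4 %, 43.3 %, 43.3 %, 43.1 %, shape hardly changes. The shape agrees, and spring stands 8.4 percentage points above the forecast, while its catalyst intermediate climbs from 38.1 % at 2.00 h to 49.6 % at 4.00 h.

    substrate + free catalyst → catalyst intermediate (k = 310 M⁻¹ h⁻¹)
    catalyst intermediate → free catalyst + target (k = 9.50 h⁻¹)
    precatalyst → free catalyst (k = 0.370 h⁻¹)
    crystals ⇌ target, rate k4*(cs4 - [target]) while solid is left; crystals form when [target] > cs4 (solubility = 40.0 mM, k = 78.0 h⁻¹)

In spring the feed takes 0.2 h, far shorter than the substrate half-life of 2.4 h through its binding to free catalyst at 4.00 h, and at the end of that feed target stands at 0.101 % against N of 2.10 %. In autumn, whose feed lasts 3.33 times as long as spring's, target at the end of the feed is 1.40 %, below spring's N of 2.10 %, and the final row value lies 0.3 points under spring.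

The runs were computed from invented constants, noise included.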